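**Plan**

- Ring carbons are called C1 (C=O), C2 (Me), C3 (side chain), C4 (quaternary: Me and pyranonyl), C5 (H), C6 (Me). The retrosynthesis masks the side-chain ketone as a silyl ether and then cuts C1–C2 and C3–C4 together.
- This leaves C2≡C3 as the alkyne of enyne 28, which already holds the whole side chain, and C1–C6=C5–C4 as cyclobutenone 16, closed by a C1–C4 bond that the target does not contain.
- The enabling feature is that the carbonyl C1 lies para to the quaternary C4 across the intact C6=C5 bond. These four atoms can be stored as a strained four-membered ring whose only acyl–C(sp3) bond is C1–C4, so a metal can open exactly that bond and place C2–C3 into it while C4 keeps its other three neighbours.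
- Forward order: pyranone ring, then the temporary four-membered ring (ketene/enol ether [2+2], loss of the auxiliary alcohol), then the cyclohexadienone ring in the key step, which also joins the side chain; desilylation and oxidation finish.
- Stereochemistry: C4 is set in the [2+2] by a (1S,2R)-2-phenylcyclohexyl enol-ether auxiliary (relayed through the temporary alkoxy-bearing carbon) and carried with retention through the nickel step. The side-chain methyl centre comes from (R)-but-3-yn-2-ol by SN2′/SE2′ chirality transfer through an allenylzinc; the E-alkene comes from syn hydrozirconation.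

Key step: step 15

Assumption: the open face of the Z-enol ether 12 is taken from the usual phenyl-shielding picture (s-trans enol ether, carbinol C–H eclipsing the vinyl group); should the sense be the reverse, the (1R,2S)-alcohol is used and nothing else changes.

Step 1
Reactants: 1 methyl 2-methyl-3-oxopentanoate; 2 N-methoxy-N-methylpropanamide
Product: 4 methyl 2,4-dimethyl-3,5-dioxoheptanoate, via sodium lithium dianion 3 (not isolated)
Conditions: NaH, THF, 0 °C; n-BuLi, 0 °C; then 2, 0 °C to rt; aq. HCl
Reagents that add atoms: none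
Why: Claisen-type C-acylation in which the more reactive terminal carbanion of the β-keto ester dianion attacks the N-methoxy-N-methylamide, whose chelated tetrahedral intermediate prevents over-addition; the methyl-bearing centres are epimerisable and vanish on aromatisation.

Step 2
Reactants: 4 methyl 2,4-dimethyl-3,5-dioxoheptanoate
Product: 5 6-ethyl-4-hydroxy-3,5-dimethyl-2H-pyran-2-one
Conditions: DBU, toluene, reflux
Reagents that add atoms: none
Why: Base-mediated enolisation and lactonisation (intramolecular transesterification, 6-exo-trig) onto the methyl ester should give the 4-hydroxy-2-pyranone, in which no stereocentre remains.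

Step 3
Reactants: 5 6-ethyl-4-hydroxy-3,5-dimethyl-2H-pyran-2-one
Product: 6 6-ethyl-2-methoxy-3,5-dimethyl-4H-pyran-4-one
Conditions: MeOTf, CH2Cl2, rt; then aq. NaHCO3
Reagents that add atoms: methyl trifluoromethanesulfonate, COS(=O)(=O)C(F)(F)F
Why: O-Methylation with a hard alkylating agent takes place at the lactone carbonyl oxygen of the neutral pyranone and, after loss of a proton, should give the 2-methoxy-4-pyranone isomer selectively.

Step 4
Reactants: 6 6-ethyl-2-methoxy-3,5-dimethyl-4H-pyran-4-one
Product: 8 2-(6-methoxy-3,5-dimethyl-4-oxo-4H-pyran-2-yl)propanoic acid, via lithium dienolate 7 (not isolated)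
Conditions: LiN(SiMe3)2, THF, −78 °C; CO2 (g); cold aq. HCl; used crude
Reagents that add atoms: carbon dioxide, O=C=O
Why: Vinylogous enolate formation at the CH2 of the 6-ethyl group (the only acidic position) followed by carboxylation; the new centre is racemic and becomes sp2 in step 7.

Step 5
Reactants: 9 (1S,2R)-2-phenylcyclohexan-1-ol
Product: 11 {(1R,2S)-2-[(prop-2-en-1-yl)oxy]cyclohexyl}benzene, via sodium alkoxide 10 (not isolated)
Conditions: NaH, THF/DMF, 0 °C; allyl bromide, rt
Reagents that add atoms: allyl bromide, C=CCBr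
Why: Williamson etherification at oxygen, which leaves both ring stereocentres untouched.

Step 6
Reactants: 11 {(1R,2S)-2-[(prop-2-en-1-yl)oxy]cyclohexyl}benzene
Product: 12 {(1R,2S)-2-[(1Z)-prop-1-en-1-yloxy]cyclohexyl}benzene
Conditions: KOt-Bu (0.3 equiv), DMSO, 60 °C
Reagents that add atoms: none
Why: Base-mediated allyl to prop-1-enyl ether isomerisation, which under kinetic control (cis-alkoxyallyl anion chelated to potassium) should give the Z isomer.

Step 7
Reactants: 8 2-(6-methoxy-3,5-dimethyl-4-oxo-4H-pyran-2-yl)propanoic acid; 12 {(1R,2S)-2-[(1Z)-prop-1-en-1-yloxy]cyclohexyl}benzene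
Product: 15 (2R,3S,4R)-4-(6-methoxy-3,5-dimethyl-4-oxo-4H-pyran-2-yl)-2,4-dimethyl-3-{[(1S,2R)-2-phenylcyclohexyl]oxy}cyclobutan-1-one, via acid chloride 13 (not isolated), via ketene 14 (not isolated)
Conditions: (COCl)2, cat. DMF, CH2Cl2, 0 °C; concentrate; 12 (1.5 equiv), Et3N, toluene, rt to 50 °C; chromatography
Reagents that add atoms: none
Why: Ketene–enol ether [2+2] cycloaddition in which the ketene carbonyl carbon bonds to the nucleophilic β-carbon of 12, the phenyl ring of the auxiliary shields one face of the s-trans Z-enol ether (sets C2 and C3, cis) and the larger pyranonyl group of the ketene takes the position cis to the alkoxy group (sets C4), minor diastereomers being removed before the next step.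

Step 8
Reactants: 15 the cyclobutanone of step 7
Product: 16 (4R)-4-(6-methoxy-3,5-dimethyl-4-oxo-4H-pyran-2-yl)-2,4-dimethylcyclobut-2-en-1-one
Conditions: DBU, CH2Cl2, 0 °C to rt
Reagents that add atoms: none
Why: E1cB β-elimination of the auxiliary alkoxide from the β-alkoxy ketone should give the cyclobutenone; C2 and C3 become sp2, while the quaternary C4, which has no α-hydrogen, keeps the configuration set in step 7.

Step 9
Reactants: 17 (2R)-but-3-yn-2-ol
Product: 18 (2R)-but-3-yn-2-yl methanesulfonate
Conditions: MsCl, Et3N, CH2Cl2, −78 to 0 °C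
Reagents that add atoms: methanesulfonyl chloride, CS(=O)(=O)Cl
Why: O-Sulfonylation, which does not touch the C–O bond and so retains configuration.

Step 10
Reactants: 18 (2R)-but-3-yn-2-yl methanesulfonate; 19 propanal
Product: 21 (3R,4S)-4-methylhex-5-yn-3-ol, via allenylzinc 20 (not isolated)
Conditions: Pd(OAc)2 (5 mol %), PPh3 (5 mol %), Et2Zn (3 equiv), THF, −78 to −20 °C
Reagents that add atoms: none
Why: Palladium-catalysed, zinc-mediated propargylation of an aldehyde: anti SN2′ attack of zerovalent palladium on 18 and transmetalation give the axially chiral allenylzinc 20, which adds to propanal through a closed SE2′ transition state, so the propargylic centre forms with net inversion ((R)-mesylate to 4S) and anti to the carbinol.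

Step 11
Reactants: 21 (3R,4S)-4-methylhex-5-yn-3-ol
Product: 22 tert-butyldimethyl{[(3R,4S)-4-methylhex-5-yn-3-yl]oxy}silane
Conditions: TBSOTf, 2,6-lutidine, CH2Cl2, 0 °C
Reagents that add atoms: tert-butyldimethylsilyl trifluoromethanesulfonate, CC(C)(C)[Si](C)(C)OS(=O)(=O)C(F)(F)F
Why: Silylation of the secondary alcohol masks the future ketone oxygen through the organometallic steps.

Step 12
Reactants: 22 tert-butyldimethyl{[(3R,4S)-4-methylhex-5-yn-3-yl]oxy}silane
Product: 24 tert-butyldimethyl{[(3R,4S)-4-methylhept-5-yn-3-yl]oxy}silane, via lithium acetylide 23 (not isolated)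
Conditions: n-BuLi, THF, −78 °C; MeI, −78 °C to rt
Reagents that add atoms: iodomethane, CI
Why: Acetylide alkylation (deprotonation of the terminal alkyne, SN2 on iodomethane), which leaves the propargylic stereocentre untouched.

Step 13
Reactants: 24 tert-butyldimethyl{[(3R,4S)-4-methylhept-5-yn-3-yl]oxy}silane
Product: 26 tert-butyl{[(3R,4S,5E)-6-iodo-4-methylhept-5-en-3-yl]oxy}dimethylsilane, via alkenylzirconocene 25 (not isolated)
Conditions: Cp2Zr(H)Cl (2 equiv), THF, 50 °C; then I2, 0 °C
Reagents that add atoms: iodine, II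
Why: Hydrozirconation–iodination: syn addition of Zr–H with zirconium at the less hindered, methyl-bearing alkyne carbon (equilibration with excess reagent) and iodinolysis with retention should give the E-trisubstituted vinyl iodide.

Step 14
Reactants: 26 the vinyl iodide of step 13; 27 propyne
Product: 28 tert-butyl{[(3R,4S,5E)-4,6-dimethylnon-5-en-7-yn-3-yl]oxy}dimethylsilane
Conditions: Pd(PPh3)2Cl2 (3 mol %), CuI (6 mol %), Et3N, THF, rt
Reagents that add atoms: none
Why: Sonogashira coupling, which retains the alkene geometry.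

Step 15
Reactants: 16 (4R)-cyclobutenone of step 8; 28 enyne of step 14
Product: 30 2-[(1S)-2-[(2E,4S,5R)-5-{[tert-butyl(dimethyl)silyl]oxy}-4-methylhept-2-en-2-yl]-1,3,5-trimethyl-4-oxocyclohexa-2,5-dien-1-yl]-6-methoxy-3,5-dimethyl-4H-pyran-4-one, via nickelacyclopentenone 29 (not isolated)
Conditions: Ni(cod)2 (10 mol %), PPh3 (20 mol %), toluene, 0 °C to rt; 28 (1.3 equiv), 16 added slowly
Reagents that add atoms: none
Why: Proposed new method: zerovalent nickel should insert into the strained acyl–C(sp3) bond C1–C4 of 16 with retention at C4 to give nickelacyclopentenone 29 (the σ-form of an η4-vinylketene complex); insertion of the alkyne of 28 into the Ni–acyl bond and C(sp2)–C(sp3) reductive elimination then form C1–C2 and C3–C4, so the six-membered ring closes by reductive elimination from a seven-membered nickelacycle (a formal [4+2]). The closest known reaction type is the Ni(cod)2-catalysed union of cyclobutenones with internal alkynes, which gives phenols through the same acyl–C4 cleavage; here C4 bears no hydrogen, so the cross-conjugated 2,5-dienone cannot tautomerise and is the product. No new stereocentre is formed: the quaternary centre is carried over with retention in both the oxidative addition and the reductive elimination as long as nickel stays on the face on which it entered, and the side-chain centres are spectators. Two selectivities are needed: cleavage of C1–C4 and not the acyl–vinyl bond C1–C6, secured by ring strain and by the weak tertiary, allylic, pyranonyl-substituted bond; and bonding of the acyl carbon to the methyl-bearing alkyne carbon, argued from the fully substituted C4 being a poor migrating group (the acyl group migrates first) and from nickel preferring the alkyne carbon conjugated to the alkene (η3-dienyl stabilisation), the orientation known for 1,3-enynes in nickel-catalysed carbonyl–alkyne couplings. Working at 0 °C to rt should keep the uncatalysed 4π ring opening of 16, which would racemise C4 through the free vinylketene, out of play.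

Step 16
Reactants: 30 the silyl ether of step 15
Product: 31 2-[(1S)-2-[(2E,4S,5R)-5-hydroxy-4-methylhept-2-en-2-yl]-1,3,5-trimethyl-4-oxocyclohexa-2,5-dien-1-yl]-6-methoxy-3,5-dimethyl-4H-pyran-4-one
Conditions: HF·pyridine, pyridine, THF, 0 °C to rt
Reagents that add atoms: none
Why: Fluoride-mediated cleavage of the silyl ether under buffered conditions, to which the dienone, the pyranone and both stereocentres should be inert.

Step 17
Reactants: 31 the alcohol of step 16
Product: 32 2-methoxy-3,5-dimethyl-6-[(1S)-1,3,5-trimethyl-2-[(2E,4S)-4-methyl-5-oxohept-2-en-2-yl]-4-oxocyclohexa-2,5-dien-1-yl]-4H-pyran-4-one (CNP0276209.1)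
Conditions: Dess–Martin periodinane, NaHCO3, CH2Cl2, 0 °C
Reagents that add atoms: none
Why: Dess–Martin oxidation under buffered, non-enolising conditions should give the β,γ-unsaturated ketone without epimerising the α-centre or moving the double bond, and it removes the auxiliary carbinol centre.

**Compound list**

1 | methyl 2-methyl-3-oxopentanoate | CCC(=O)C(C)C(=O)OC | starting material
2 | N-methoxy-N-methylpropanamide | CCC(=O)N(C)OC | starting material
3 | sodium lithium 1-methoxy-2-methylpenta-1,3-diene-1,3-diolate (dianion of 1) | CC=C([O-])C(C)=C([O-])OC.[Na+].[Li+] | intermediate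
4 | methyl 2,4-dimethyl-3,5-dioxoheptanoate (stereoisomer and enol mixture) | CCC(=O)C(C)C(=O)C(C)C(=O)OC | intermediate
5 | 6-ethyl-4-hydroxy-3,5-dimethyl-2H-pyran-2-one | CCc1oc(=O)c(C)c(O)c1C | intermediate
6 | 6-ethyl-2-methoxy-3,5-dimethyl-4H-pyran-4-one | CCc1oc(OC)c(C)c(=O)c1C | intermediate
7 | lithium 2-ethylidene-6-methoxy-3,5-dimethyl-2H-pyran-4-olate | CC=C1OC(OC)=C(C)C([O-])=C1C.[Li+] | intermediate
8 | 2-(6-methoxy-3,5-dimethyl-4-oxo-4H-pyran-2-yl)propanoic acid (racemic) | CC(C(=O)O)c1oc(OC)c(C)c(=O)c1C | intermediate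
9 | (1S,2R)-2-phenylcyclohexan-1-ol | O[C@H]1CCCC[C@@H]1c1ccccc1 | starting material
10 | sodium (1S,2R)-2-phenylcyclohexan-1-olate | [Na+].[O-][C@H]1CCCC[C@@H]1c1ccccc1 | intermediate
11 | {(1R,2S)-2-[(prop-2-en-1-yl)oxy]cyclohexyl}benzene | C=CCO[C@H]1CCCC[C@@H]1c1ccccc1 | intermediate
12 | {(1R,2S)-2-[(1Z)-prop-1-en-1-yloxy]cyclohexyl}benzene | C/C=C\O[C@H]1CCCC[C@@H]1c1ccccc1 | intermediate
13 | 2-(6-methoxy-3,5-dimethyl-4-oxo-4H-pyran-2-yl)propanoyl chloride | CC(C(=O)Cl)c1oc(OC)c(C)c(=O)c1C | intermediate
14 | 2-methoxy-3,5-dimethyl-6-(1-oxoprop-1-en-2-yl)-4H-pyran-4-one (ketene) | CC(=C=O)c1oc(OC)c(C)c(=O)c1C | intermediate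
15 | (2R,3S,4R)-4-(6-methoxy-3,5-dimethyl-4-oxo-4H-pyran-2-yl)-2,4-dimethyl-3-{[(1S,2R)-2-phenylcyclohexyl]oxy}cyclobutan-1-one | O=C1[C@H](C)[C@H](O[C@H]2CCCC[C@@H]2c2ccccc2)[C@]1(C)c1oc(OC)c(C)c(=O)c1C | intermediate
16 | (4R)-4-(6-methoxy-3,5-dimethyl-4-oxo-4H-pyran-2-yl)-2,4-dimethylcyclobut-2-en-1-one | O=C1C(C)=C[C@]1(C)c1oc(OC)c(C)c(=O)c1C | intermediate
17 | (2R)-but-3-yn-2-ol | C#C[C@@H](C)O | starting material
18 | (2R)-but-3-yn-2-yl methanesulfonate | C#C[C@@H](C)OS(C)(=O)=O | intermediate
19 | propanal | CCC=O | starting material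
20 | (buta-1,2-dien-1-yl)(ethyl)zinc, (Sa) axis | CC[Zn]C([H])=[C@@]=C([H])C | intermediate
21 | (3R,4S)-4-methylhex-5-yn-3-ol | CC[C@@H](O)[C@@H](C)C#C | intermediate
22 | tert-butyldimethyl{[(3R,4S)-4-methylhex-5-yn-3-yl]oxy}silane | CC[C@@H](O[Si](C)(C)C(C)(C)C)[C@@H](C)C#C | intermediate
23 | lithium acetylide of 22 | CC[C@@H](O[Si](C)(C)C(C)(C)C)[C@@H](C)C#C[Li] | intermediate
24 | tert-butyldimethyl{[(3R,4S)-4-methylhept-5-yn-3-yl]oxy}silane | CC[C@@H](O[Si](C)(C)C(C)(C)C)[C@@H](C)C#CC | intermediate
25 | chlorobis(cyclopentadienyl)[(2E,4S,5R)-5-{[tert-butyl(dimethyl)silyl]oxy}-4-methylhept-2-en-2-yl]zirconium | CC[C@@H](O[Si](C)(C)C(C)(C)C)[C@@H](C)/C=C(\C)[Zr](Cl)(C1C=CC=C1)C1C=CC=C1 | intermediate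
26 | tert-butyl{[(3R,4S,5E)-6-iodo-4-methylhept-5-en-3-yl]oxy}dimethylsilane | CC[C@@H](O[Si](C)(C)C(C)(C)C)[C@@H](C)/C=C(\C)I | intermediate
27 | propyne | CC#C | starting material
28 | tert-butyl{[(3R,4S,5E)-4,6-dimethylnon-5-en-7-yn-3-yl]oxy}dimethylsilane | CC[C@@H](O[Si](C)(C)C(C)(C)C)[C@@H](C)/C=C(\C)C#CC | intermediate
29 | 3,5-dimethyl-5-(6-methoxy-3,5-dimethyl-4-oxo-4H-pyran-2-yl)-1-nickelacyclopent-3-en-2-one, C5 configured as C4 of 16 (PPh3 ligands on nickel not drawn) | O=C1C(C)=C[C@](C)(c2oc(OC)c(C)c(=O)c2C)[Ni]1 | intermediate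
30 | 2-[(1S)-2-[(2E,4S,5R)-5-{[tert-butyl(dimethyl)silyl]oxy}-4-methylhept-2-en-2-yl]-1,3,5-trimethyl-4-oxocyclohexa-2,5-dien-1-yl]-6-methoxy-3,5-dimethyl-4H-pyran-4-one | CC[C@@H](O[Si](C)(C)C(C)(C)C)[C@@H](C)/C=C(\C)C1=C(C)C(=O)C(C)=C[C@]1(C)c1oc(OC)c(C)c(=O)c1C | intermediate
31 | 2-[(1S)-2-[(2E,4S,5R)-5-hydroxy-4-methylhept-2-en-2-yl]-1,3,5-trimethyl-4-oxocyclohexa-2,5-dien-1-yl]-6-methoxy-3,5-dimethyl-4H-pyran-4-one | CC[C@@H](O)[C@@H](C)/C=C(\C)C1=C(C)C(=O)C(C)=C[C@]1(C)c1oc(OC)c(C)c(=O)c1C | intermediate
32 | 2-methoxy-3,5-dimethyl-6-[(1S)-1,3,5-trimethyl-2-[(2E,4S)-4-methyl-5-oxohept-2-en-2-yl]-4-oxocyclohexa-2,5-dien-1-yl]-4H-pyran-4-one | CCC(=O)[C@@H](C)/C=C(\C)C1=C(C)C(=O)C(C)=C[C@]1(C)c1oc(OC)c(C)c(=O)c1C | target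

**Step count**

Total: 17 steps. Longest linear sequence: 9 steps (steps 1–4, 7, 8, 15–17 from 1; equally steps 9–17 from 17).

**Steps most likely to fail**

Step 15 (Proposed new method). Three processes could defeat it:
- Reverse orientation: if the alkyne inserts into the Ni–C4 bond before the Ni–acyl bond, C4 would bond to the methyl-bearing alkyne carbon and the regioisomeric dienone would form.
- Loss of configuration at C4: nickel could change faces in an η4-vinylketene intermediate, or 16 could ring-open thermally.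
- Low turnover: the enyne could oligomerise, or reductive elimination to the congested C3–C4 bond could be slow.

The fallback is the known anionic ring expansion of cyclobutenones with alkenyllithiums, in which C1–C2 is made by carbonyl addition and so cannot be misplaced. It sets out from enyne 28 and cyclobutenone 16. Hydrozirconation of the alkyne of 28 with Cp2Zr(H)Cl and iodinolysis should give tert-butyl{[(3R,4S,5E,7E)-8-iodo-4,6-dimethylnona-5,7-dien-3-yl]oxy}dimethylsilane F1. Iodine–lithium exchange (t-BuLi, −78 °C), addition to the carbonyl group of 16, warming (alkoxide-accelerated conrotatory 4π ring opening, then disrotatory 6π electrocyclisation that forms C3–C4) and quenching with Me3SiCl should give the silyl dienol ether 2-[2-[(2E,4S,5R)-5-{[tert-butyl(dimethyl)silyl]oxy}-4-methylhept-2-en-2-yl]-1,3,5-trimethyl-4-[(trimethylsilyl)oxy]cyclohexa-3,5-dien-1-yl]-6-methoxy-3,5-dimethyl-4H-pyran-4-one F2 as a mixture of ring diastereomers. Dehydrogenation with DDQ then returns the route to 30. Because C4 becomes planar in the trienolate, 30 would form together with its C4 epimer, the (1R)-cyclohexadienyl isomer F3. The two are diastereomers, since the side chain is enantiopure, and are separated by HPLC; racemic cyclobutenone serves equally in this variant.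

Step 7. The hindered disubstituted ketene may dimerise faster than it adds to the Z-enol ether, the addition may pass through a zwitterion that loses the cis geometry, or the facial and C4 selectivities may be too low for the diastereomers to be purified. The fallback drops the auxiliary and sets out from acid 8. The ketene is generated as before and trapped with commercial ethyl prop-1-enyl ether to give racemic 3-ethoxy-4-(6-methoxy-3,5-dimethyl-4-oxo-4H-pyran-2-yl)-2,4-dimethylcyclobutan-1-one F4. DBU elimination gives racemic 4-(6-methoxy-3,5-dimethyl-4-oxo-4H-pyran-2-yl)-2,4-dimethylcyclobut-2-en-1-one F5, and preparative chromatography on a chiral stationary phase delivers the (R)-enantiomer, which is 16.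

Step 8. Loss of the alkoxide may be reversible (conjugate re-addition of the alcohol to the strained enone), or the base may open the four-membered ring by retro-Claisen-type cleavage. The fallback reaches 16 at the enone oxidation level without a base-mediated elimination, setting out from alcohol 9 and acid 8. Alcohol 9 is converted (KH, trichloroethene; n-BuLi; MeI) into {(1R,2S)-2-(prop-1-yn-1-yloxy)cyclohexyl}benzene F6. [2+2] cycloaddition of F6 with ketene 14 should give (4S)-4-(6-methoxy-3,5-dimethyl-4-oxo-4H-pyran-2-yl)-2,4-dimethyl-3-{[(1S,2R)-2-phenylcyclohexyl]oxy}cyclobut-2-en-1-one F7 together with its (4R)-epimer F8, which is removed by chromatography. 1,2-Reduction of F7 with i-Bu2AlH at −78 °C gives the cyclobutenol 2-[2-hydroxy-1,3-dimethyl-4-{[(1S,2R)-2-phenylcyclohexyl]oxy}cyclobut-3-en-1-yl]-6-methoxy-3,5-dimethyl-4H-pyran-4-one F9. Dilute aqueous acid (enol-ether hydrolysis, loss of water, 1,3-carbonyl transposition) then gives 16.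

Further compounds
F1 | step 15 | tert-butyl{[(3R,4S,5E,7E)-8-iodo-4,6-dimethylnona-5,7-dien-3-yl]oxy}dimethylsilane | CC[C@@H](O[Si](C)(C)C(C)(C)C)[C@@H](C)/C=C(\C)/C=C(\C)I
F2 | step 15 | 2-[2-[(2E,4S,5R)-5-{[tert-butyl(dimethyl)silyl]oxy}-4-methylhept-2-en-2-yl]-1,3,5-trimethyl-4-[(trimethylsilyl)oxy]cyclohexa-3,5-dien-1-yl]-6-methoxy-3,5-dimethyl-4H-pyran-4-one (ring diastereomers) | CC[C@@H](O[Si](C)(C)C(C)(C)C)[C@@H](C)/C=C(\C)C1C(C)=C(O[Si](C)(C)C)C(C)=CC1(C)c1oc(OC)c(C)c(=O)c1C
F3 | step 15 | 2-[(1R)-2-[(2E,4S,5R)-5-{[tert-butyl(dimethyl)silyl]oxy}-4-methylhept-2-en-2-yl]-1,3,5-trimethyl-4-oxocyclohexa-2,5-dien-1-yl]-6-methoxy-3,5-dimethyl-4H-pyran-4-one | CC[C@@H](O[Si](C)(C)C(C)(C)C)[C@@H](C)/C=C(\C)C1=C(C)C(=O)C(C)=C[C@@]1(C)c1oc(OC)c(C)c(=O)c1C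
F4 | step 7 | 3-ethoxy-4-(6-methoxy-3,5-dimethyl-4-oxo-4H-pyran-2-yl)-2,4-dimethylcyclobutan-1-one (racemic) | CCOC1C(C)C(=O)C1(C)c1oc(OC)c(C)c(=O)c1C
F5 | step 7 | 4-(6-methoxy-3,5-dimethyl-4-oxo-4H-pyran-2-yl)-2,4-dimethylcyclobut-2-en-1-one (racemic) | O=C1C(C)=CC1(C)c1oc(OC)c(C)c(=O)c1C
F6 | step 8 | {(1R,2S)-2-(prop-1-yn-1-yloxy)cyclohexyl}benzene | CC#CO[C@H]1CCCC[C@@H]1c1ccccc1
F7 | step 8 | (4S)-4-(6-methoxy-3,5-dimethyl-4-oxo-4H-pyran-2-yl)-2,4-dimethyl-3-{[(1S,2R)-2-phenylcyclohexyl]oxy}cyclobut-2-en-1-one | O=C1C(C)=C(O[C@H]2CCCC[C@@H]2c2ccccc2)[C@@]1(C)c1oc(OC)c(C)c(=O)c1C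
F8 | step 8 | (4R)-4-(6-methoxy-3,5-dimethyl-4-oxo-4H-pyran-2-yl)-2,4-dimethyl-3-{[(1S,2R)-2-phenylcyclohexyl]oxy}cyclobut-2-en-1-one | O=C1C(C)=C(O[C@H]2CCCC[C@@H]2c2ccccc2)[C@]1(C)c1oc(OC)c(C)c(=O)c1C
F9 | step 8 | 2-[2-hydroxy-1,3-dimethyl-4-{[(1S,2R)-2-phenylcyclohexyl]oxy}cyclobut-3-en-1-yl]-6-methoxy-3,5-dimethyl-4H-pyran-4-one (carbinol epimers) | OC1C(C)=C(O[C@H]2CCCC[C@@H]2c2ccccc2)[C@@]1(C)c1oc(OC)c(C)c(=O)c1C
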